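**Plan**

- Retrosynthesis: open the C10′–O–C4′ ether (to absinthin); cut C2–C2′ and C3–C5′ by retro-Diels–Alder (to two artabsin units); cut C4–C5 of the cyclopentadiene (to a vinylallene); cut C1–C2 (to an enol triflate and but-3-yn-2-ol); then the lactone C–O, C5=C6 (metathesis), C7–C11 (Claisen), C6–C7 and C1–C5, back to (S)-linalool.
- Enabling feature: the cyclopentadiene C1–C5 with its C4 methyl (guaiane numbering) is, without the C4–C5 bond, a vinylallene C5=C1–C2=C3=C4 on the cycloheptene. This is the pentadienyl array for a gold-induced 4π closure; the same ring later serves as diene in one half and dienophile in the other.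
- Forward order of rings: seven-membered carbocycle (step 9), trans γ-lactone (step 12), cyclopentadiene (step 16), norbornene core by Diels–Alder dimerization (step 18), oxolane bridge (step 19).
- Stereochemistry: C10 from (S)-linalool; C7 and C11 from a CBS-set carbinol relayed through a chair Ireland–Claisen rearrangement; C6 by conjugate borylation anti to the C7 side chain; C1, C2, C3, C1′, C2′, C5′ from the endo Diels–Alder on the C1–H faces; C4′ fixed by the tether.

Key step: step 16

Assumption: guaiane numbering (C1–C15, primed in the second half) is used for all intermediates; (S)-linalool of high enantiomeric purity is taken as purchasable, and racemic but-3-yn-2-ol is used because its stereo-elements are erased in step 16.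

**Route**

Step 1
Reactants: 1 (S)-linalool
Product: 2 O-triethylsilyl-(S)-linalool
Conditions: Et3SiOTf, 2,6-lutidine, CH2Cl2, −78 → 0 °C
Reagents that add atoms: triethylsilyl trifluoromethanesulfonate, CC[Si](CC)(CC)OS(=O)(=O)C(F)(F)F
Why: Silylation of the tertiary alcohol with a silyl triflate and a hindered pyridine base is routine and masks the hydroxyl for the oxidative, organometallic and gold steps; the C10 stereocentre of linalool is carried over unchanged.

Step 2
Reactants: 2 O-triethylsilyl-(S)-linalool
Product: 3 (2S)-2-methyl-2-(triethylsilyloxy)pentanedial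
Conditions: O3, CH2Cl2, −78 °C; then PPh3, −78 °C → rt
Reagents that add atoms: ozone, [O-][O+]=O
Why: Ozonolysis with reductive work-up cleaves the trisubstituted and the monosubstituted alkene in one operation (losing acetone and formaldehyde), and the aldehyde at the quaternary, silyloxy-bearing carbon cannot enolize, so C10 is safe.

Step 3
Reactants: 3 (2S)-2-methyl-2-(triethylsilyloxy)pentanedial; 4 1-(triphenylphosphoranylidene)propan-2-one
Product: 5 (2S,5E)-2-methyl-7-oxo-2-(triethylsilyloxy)oct-5-enal
Conditions: 4 (1.0 equiv), CH2Cl2, 0 °C → rt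
Reagents that add atoms: none
Why: Wittig olefination with a stabilized acyl ylide is (E)-selective and very sensitive to steric hindrance, so one equivalent should react at the unhindered C7 formyl group and leave the neopentyl-type C1 aldehyde untouched.

Step 4
Reactants: 5 (2S,5E)-2-methyl-7-oxo-2-(triethylsilyloxy)oct-5-enal; 6 vinyl bromide
Product: 7 (3E,7S)-7-methyl-7-(triethylsilyloxy)-8-(trimethylsilyloxy)deca-3,9-dien-2-one (both C1 epimers)
Conditions: CrCl2 (15 mol %), NiCl2 (2 mol %), Mn, Me3SiCl, THF/DMF, rt
Reagents that add atoms: chlorotrimethylsilane, C[Si](C)(C)Cl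
Why: Nozaki–Hiyama–Kishi vinylation, run catalytically in chromium with Mn as reductant and Me3SiCl for turnover, adds the vinylchromium species to aldehydes but not to ketones or enones and hands over the C1 carbinol directly as its trimethylsilyl ether; the C1 configuration is left undefined because C1 becomes a ketone in step 10.

Step 5
Reactants: 7 silyl-protected dienone
Product: 8 (2S,3E,7S)-7-methyl-7-(triethylsilyloxy)-8-(trimethylsilyloxy)deca-3,9-dien-2-ol (both C1 epimers)
Conditions: (R)-2-methyl-CBS-oxazaborolidine (20 mol %), catecholborane, toluene, −78 °C; then MeOH, pH 7 buffer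
Reagents that add atoms: none
Why: Corey–Bakshi–Shibata reduction: the (R)-oxazaborolidine binds the enone with the alkenyl arm as the large group and directs 1,2-hydride delivery to give the (S)-allylic alcohol, while catecholborane at low temperature leaves the vinyl group and the silyl ethers alone.

Step 6
Reactants: 8 (S)-allylic alcohol; 9 propanoyl chloride
Product: 10 (2S,3E,7S)-7-methyl-7-(triethylsilyloxy)-8-(trimethylsilyloxy)deca-3,9-dien-2-yl propanoate (both C1 epimers)
Conditions: 9, pyridine, DMAP (cat.), CH2Cl2, 0 °C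
Reagents that add atoms: none
Why: Standard acylation of the secondary allylic alcohol installs the propanoate (C11–C13) needed for the sigmatropic step without touching the stereocentre.

Step 7
Reactants: 10 allylic propanoate
Product: 13 (2S,3R,6S)-7-hydroxy-2,6-dimethyl-3-[(1E)-prop-1-enyl]-6-(triethylsilyloxy)non-8-enoic acid (both C1 epimers), via (Z)-silyl ketene acetal 11 (not isolated), via rearranged bis-silyl ester 12 (not isolated)
Conditions: LiN(iPr)2, THF/DMPU, −78 °C; Me3SiCl/Et3N; −78 → 50 °C; then aq. citric acid, MeOH, rt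
Reagents that add atoms: none
Why: Ireland–Claisen rearrangement: deprotonation in THF/DMPU should give mainly the (Z)-silyl ketene acetal, and the chair transition state with the carbinol methyl, the chain at C7 and the enolate methyl all equatorial transfers the (S)-carbinol chirality to C7 (R), sets C11 (S) syn to it and leaves an (E)-propenyl group; mild acidic methanol then cleaves the silyl ester and the labile trimethylsilyl ether but not the tertiary triethylsilyl ether.

Step 8
Reactants: 13 hydroxy acid
Product: 14 methyl (2S,3R,6S)-7-hydroxy-2,6-dimethyl-3-[(1E)-prop-1-enyl]-6-(triethylsilyloxy)non-8-enoate (both C1 epimers)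
Conditions: Me3SiCHN2, MeOH/toluene, 0 °C
Reagents that add atoms: (trimethylsilyl)diazomethane, C[Si](C)(C)C=[N+]=[N-]
Why: Esterification with (trimethylsilyl)diazomethane is neutral and chemoselective for the carboxylic acid, protecting C12 as the methyl ester for the metathesis, oxidation and borylation steps.

Step 9
Reactants: 14 diene ester
Product: 15 methyl (2S)-2-[(1R,5S)-4-hydroxy-5-methyl-5-(triethylsilyloxy)cyclohept-2-en-1-yl]propanoate (both C1 epimers)
Conditions: second-generation Grubbs catalyst (5 mol %), CH2Cl2 (5 mM), 40 °C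
Reagents that add atoms: none
Why: Ring-closing metathesis of the vinyl carbinol and the propenyl group closes the seven-membered ring at C5=C6 with loss of propene; no stereocentre is formed or touched.

Step 10
Reactants: 15 cycloheptenol
Product: 16 methyl (2S)-2-[(1R,5S)-5-methyl-4-oxo-5-(triethylsilyloxy)cyclohept-2-en-1-yl]propanoate
Conditions: Dess–Martin periodinane, NaHCO3, CH2Cl2, 0 °C → rt
Reagents that add atoms: none
Why: Dess–Martin oxidation of the allylic alcohol merges both C1 epimers into the single cycloheptenone without acid or base that could move the double bond or epimerize C7.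

Step 11
Reactants: 16 cycloheptenone
Product: 18 methyl (2S)-2-[(1S,2R,5S)-2-hydroxy-5-methyl-4-oxo-5-(triethylsilyloxy)cycloheptyl]propanoate, via β-boryl ketone 17 (not isolated)
Conditions: CuCl (5 mol %), bis[2-(diphenylphosphino)phenyl] ether (5 mol %), NaOtBu (10 mol %), B2pin2, MeOH, THF, rt; then NaBO3·4H2O, THF/H2O, rt
Reagents that add atoms: sodium perborate, [Na+].[O-]OB=O
Why: Copper-catalysed conjugate borylation: the bulky boryl–copper species should add to C6 of the enone from the face opposite the adjacent C7 side chain, and perborate oxidation of the C–B bond with retention gives the trans C6 hydroxyl (R).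

Step 12
Reactants: 18 β-hydroxy ketone ester
Product: 19 (3S,3aS,6S,8aR)-3,6-dimethyl-6-(triethylsilyloxy)hexahydro-2H-cyclohepta[b]furan-2,7(3H)-dione
Conditions: pyridinium p-toluenesulfonate (cat.), benzene, 50 °C
Reagents that add atoms: none
Why: Acid-catalysed lactonization of the γ-hydroxy ester (5-exo-trig acyl substitution) closes the trans-fused γ-lactone, both new ring bonds being equatorial on the cycloheptanone, under conditions too mild to dehydrate the β-oxygenated ketone.

Step 13
Reactants: 19 keto lactone
Product: 20 (3S,3aS,6S,8aS)-3,6-dimethyl-2-oxo-6-(triethylsilyloxy)-3,3a,4,5,6,8a-hexahydro-2H-cyclohepta[b]furan-7-yl trifluoromethanesulfonate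
Conditions: KN(SiMe3)2, N-(5-chloropyridin-2-yl)bis(trifluoromethanesulfonimide), THF, −78 °C
Reagents that add atoms: N-(5-chloropyridin-2-yl)-1,1,1-trifluoro-N-(trifluoromethylsulfonyl)methanesulfonamide, FC(F)(F)S(=O)(=O)N(c1ccc(Cl)cn1)S(=O)(=O)C(F)(F)F
Why: Kinetic enolate O-sulfonylation: C10 is quaternary, so the amide base can only deprotonate C5 (the ketone α-hydrogens being more acidic than the lactone C11–H), and the enolate is trapped at −78 °C before the lactone carboxylate can be expelled, an E1cB process already slowed because the equatorial C6–O bond of the trans-fused lactone lies near the nodal plane of the enolate.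

Step 14
Reactants: 20 enol triflate; 21 but-3-yn-2-ol
Product: 22 (3S,3aS,6S,8aS)-7-(3-hydroxybut-1-ynyl)-3,6-dimethyl-6-(triethylsilyloxy)-3,3a,4,5,6,8a-hexahydro-2H-cyclohepta[b]furan-2-one (both carbinol epimers)
Conditions: PdCl2(PPh3)2 (5 mol %), CuI (10 mol %), iPr2NH, THF, rt
Reagents that add atoms: none
Why: Sonogashira coupling: oxidative addition of zerovalent palladium into the enol triflate and transfer of the copper acetylide of 21 forge C1–C2 at room temperature, mild enough to leave the allylic lactone C–O bond un-ionized; the carbinol centre of racemic 21 is carried as a mixture.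

Step 15
Reactants: 22 enynol
Product: 25 (3S,3aS,6S,8aS)-7-(buta-1,2-dienyl)-3,6-dimethyl-6-(triethylsilyloxy)-3,3a,4,5,6,8a-hexahydro-2H-cyclohepta[b]furan-2-one (both allene epimers), via N-propargyl sulfonylhydrazine 23 (not isolated), via propargylic diazene 24 (not isolated)
Conditions: 2-nitrobenzenesulfonylhydrazide, PPh3, diethyl azodicarboxylate, THF, −15 °C → rt
Reagents that add atoms: none
Why: Myers allene synthesis: Mitsunobu displacement of the propargylic alcohol by the arenesulfonylhydrazide, loss of sulfinic acid to the propargylic diazene and retro-ene loss of N2 deliver hydrogen to C2 and give the 1,3-disubstituted allene under neutral conditions; the allene axis is formed as both epimers, which is immaterial.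

Step 16
Reactants: 25 vinylallene
Product: 27 10-O-triethylsilyl artabsin, via 5H-cyclopentadiene isomer 26 (not isolated)
Conditions: Ph3PAuCl (2 mol %), AgSbF6 (2 mol %), CH2Cl2, 0 °C; filtration through basic alumina; then benzene, 40 °C
Reagents that add atoms: none
Why: Cationic monovalent gold (Ph3PAu+) binds the allene at C3, turning C5=C1–C2=C3=C4 into an aurated pentadienyl cation that closes the C4–C5 bond by a conrotatory 4π (Nazarov-type) electrocyclization, the only ring formed being the five-membered carbocycle. A 1,2-hydride shift from C4 to the gold carbene carbon C3 and loss of gold release the 5H-diene 26, and suprafacial 1,5-hydrogen shifts on warming move the sp3 position to C3, giving the constitution of the natural diene (C1=C2, C4=C5). The closest known reaction type is the gold-catalysed cycloisomerization of vinylallenes to cyclopentadienes, a metal variant of the Nazarov cyclization. No stereocentre is created in 27: the transient centres at C4 and C5 are erased by the hydrogen shifts, so torquoselectivity and the allene configuration are immaterial and both epimers of 25 converge. The step needs chemoselective activation of the allene and a single connectivity: the s-cis vinylallene is the only such π-array present, C10 is capped as the silyl ether so that no hydroxyl can add to the gold-activated allene, and the lactone and silyl ether are inert to the neutral, low-temperature conditions.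

Step 17
Reactants: 27 10-O-triethylsilyl artabsin
Product: 28 artabsin
Conditions: HF·pyridine, pyridine, THF, 0 °C → rt
Reagents that add atoms: none
Why: Pyridine-buffered HF cleaves the tertiary triethylsilyl ether without the strong base that would deprotonate the cyclopentadiene (and eject the C6 carboxylate) or the strong acid that would dehydrate the tertiary alcohol.

Step 18
Reactants: 28 artabsin (two molecules)
Product: 31 absinthin, via ring-fusion diene isomer 29 (not isolated), via C1-H diene isomer 30 (not isolated)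
Conditions: neat film (or ≥ 2 M in benzene), argon, dark, rt → 40 °C
Reagents that add atoms: none
Why: Two suprafacial 1,5-hydrogen shifts (C3 to C2, then C2 to C1) convert artabsin reversibly into the C1-H 2,4-diene 30, which dimerizes by an endo Diels–Alder reaction in which C2′=C3′–C4′=C5′ of one molecule is the diene and the disubstituted C2=C3 bond of a second is the dienophile, both reacting on the face of their C1–H (anti to C10) so that C2–C2′ and C3–C5′ and the stereocentres C1, C2, C3, C1′, C2′ and C5′ arise together; the thermal dimerization of this class of guaianolide cyclopentadienes is a known process.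

Step 19
Reactants: 31 absinthin
Product: 32 anabsinthin
Conditions: p-TsOH·H2O (10 mol %), CH2Cl2, rt
Reagents that add atoms: none
Why: Acid-catalysed hydroalkoxylation: Markovnikov protonation of the trisubstituted C3′=C4′ alkene at C3′ gives the tertiary C4′ cation, which the C10′ hydroxyl, held on the same side of the norbornene by the bridge carbon C1′, captures in a 5-exo closure to the oxolane, fixing C4′; this isomerization of absinthin is known.

**Compound list**

1 | (S)-linalool | C=C[C@@](C)(O)CCC=C(C)C | starting material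
2 | O-triethylsilyl-(S)-linalool | C=C[C@@](C)(O[Si](CC)(CC)CC)CCC=C(C)C | intermediate
3 | (2S)-2-methyl-2-(triethylsilyloxy)pentanedial | O=CCC[C@](C)(O[Si](CC)(CC)CC)C=O | intermediate
4 | 1-(triphenylphosphoranylidene)propan-2-one | CC(=O)C=P(c1ccccc1)(c1ccccc1)c1ccccc1 | starting material
5 | (2S,5E)-2-methyl-7-oxo-2-(triethylsilyloxy)oct-5-enal | CC(=O)/C=C/CC[C@](C)(O[Si](CC)(CC)CC)C=O | intermediate
6 | vinyl bromide | C=CBr | starting material
7 | (3E,7S)-7-methyl-7-(triethylsilyloxy)-8-(trimethylsilyloxy)deca-3,9-dien-2-one, both C1 epimers | CC(=O)/C=C/CC[C@](C)(O[Si](CC)(CC)CC)C(O[Si](C)(C)C)C=C | intermediate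
8 | (2S,3E,7S)-7-methyl-7-(triethylsilyloxy)-8-(trimethylsilyloxy)deca-3,9-dien-2-ol, both C1 epimers | C[C@H](O)/C=C/CC[C@](C)(O[Si](CC)(CC)CC)C(O[Si](C)(C)C)C=C | intermediate
9 | propanoyl chloride | CCC(=O)Cl | starting material
10 | (2S,3E,7S)-7-methyl-7-(triethylsilyloxy)-8-(trimethylsilyloxy)deca-3,9-dien-2-yl propanoate, both C1 epimers | CCC(=O)O[C@@H](C)/C=C/CC[C@](C)(O[Si](CC)(CC)CC)C(O[Si](C)(C)C)C=C | intermediate
11 | (Z)-trimethylsilyl ketene acetal of 10 | C/C=C(\O[Si](C)(C)C)O[C@@H](C)/C=C/CC[C@](C)(O[Si](CC)(CC)CC)C(O[Si](C)(C)C)C=C | intermediate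
12 | trimethylsilyl (2S,3R,6S)-2,6-dimethyl-3-[(1E)-prop-1-enyl]-6-(triethylsilyloxy)-7-(trimethylsilyloxy)non-8-enoate | C[Si](C)(C)OC(=O)[C@@H](C)[C@@H](/C=C/C)CC[C@](C)(O[Si](CC)(CC)CC)C(O[Si](C)(C)C)C=C | intermediate
13 | (2S,3R,6S)-7-hydroxy-2,6-dimethyl-3-[(1E)-prop-1-enyl]-6-(triethylsilyloxy)non-8-enoic acid, both C1 epimers | OC(=O)[C@@H](C)[C@@H](/C=C/C)CC[C@](C)(O[Si](CC)(CC)CC)C(O)C=C | intermediate
14 | methyl (2S,3R,6S)-7-hydroxy-2,6-dimethyl-3-[(1E)-prop-1-enyl]-6-(triethylsilyloxy)non-8-enoate, both C1 epimers | COC(=O)[C@@H](C)[C@@H](/C=C/C)CC[C@](C)(O[Si](CC)(CC)CC)C(O)C=C | intermediate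
15 | methyl (2S)-2-[(1R,5S)-4-hydroxy-5-methyl-5-(triethylsilyloxy)cyclohept-2-en-1-yl]propanoate, both C1 epimers | COC(=O)[C@@H](C)[C@@H]1CC[C@](C)(O[Si](CC)(CC)CC)C(O)C=C1 | intermediate
16 | methyl (2S)-2-[(1R,5S)-5-methyl-4-oxo-5-(triethylsilyloxy)cyclohept-2-en-1-yl]propanoate | COC(=O)[C@@H](C)[C@@H]1CC[C@](C)(O[Si](CC)(CC)CC)C(=O)C=C1 | intermediate
17 | methyl (2S)-2-[(1R,2R,5S)-5-methyl-4-oxo-2-(4,4,5,5-tetramethyl-1,3,2-dioxaborolan-2-yl)-5-(triethylsilyloxy)cycloheptyl]propanoate | COC(=O)[C@@H](C)[C@@H]1CC[C@](C)(O[Si](CC)(CC)CC)C(=O)C[C@H]1B1OC(C)(C)C(C)(C)O1 | intermediate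
18 | methyl (2S)-2-[(1S,2R,5S)-2-hydroxy-5-methyl-4-oxo-5-(triethylsilyloxy)cycloheptyl]propanoate | COC(=O)[C@@H](C)[C@@H]1CC[C@](C)(O[Si](CC)(CC)CC)C(=O)C[C@H]1O | intermediate
19 | (3S,3aS,6S,8aR)-3,6-dimethyl-6-(triethylsilyloxy)hexahydro-2H-cyclohepta[b]furan-2,7(3H)-dione (trans-fused keto lactone) | O=C1C[C@H]2OC(=O)[C@@H](C)[C@@H]2CC[C@]1(C)O[Si](CC)(CC)CC | intermediate
20 | (3S,3aS,6S,8aS)-3,6-dimethyl-2-oxo-6-(triethylsilyloxy)-3,3a,4,5,6,8a-hexahydro-2H-cyclohepta[b]furan-7-yl trifluoromethanesulfonate | O=S(=O)(OC1=C[C@H]2OC(=O)[C@@H](C)[C@@H]2CC[C@]1(C)O[Si](CC)(CC)CC)C(F)(F)F | intermediate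
21 | but-3-yn-2-ol (racemic) | CC(O)C#C | starting material
22 | (3S,3aS,6S,8aS)-7-(3-hydroxybut-1-ynyl)-3,6-dimethyl-6-(triethylsilyloxy)-3,3a,4,5,6,8a-hexahydro-2H-cyclohepta[b]furan-2-one, both carbinol epimers | CC(O)C#CC1=C[C@H]2OC(=O)[C@@H](C)[C@@H]2CC[C@]1(C)O[Si](CC)(CC)CC | intermediate
23 | N-propargyl-N-(2-nitrobenzenesulfonyl)hydrazine derived from 22 | CC(N(N)S(=O)(=O)c1ccccc1[N+](=O)[O-])C#CC1=C[C@H]2OC(=O)[C@@H](C)[C@@H]2CC[C@]1(C)O[Si](CC)(CC)CC | intermediate
24 | propargylic diazene derived from 23 | CC(N=N)C#CC1=C[C@H]2OC(=O)[C@@H](C)[C@@H]2CC[C@]1(C)O[Si](CC)(CC)CC | intermediate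
25 | (3S,3aS,6S,8aS)-7-(buta-1,2-dienyl)-3,6-dimethyl-6-(triethylsilyloxy)-3,3a,4,5,6,8a-hexahydro-2H-cyclohepta[b]furan-2-one, both allene epimers | CC=C=CC1=C[C@H]2OC(=O)[C@@H](C)[C@@H]2CC[C@]1(C)O[Si](CC)(CC)CC | intermediate
26 | 10-O-triethylsilyl 5H-diene isomer (C1=C2, C3=C4; C5 sp3, configuration open) | CC1=CC=C2C1[C@H]1OC(=O)[C@@H](C)[C@@H]1CC[C@]2(C)O[Si](CC)(CC)CC | intermediate
27 | 10-O-triethylsilyl artabsin, (3S,3aS,6S,9bS)-3,6,9-trimethyl-6-(triethylsilyloxy)-3a,4,5,6,8,9b-hexahydroazuleno[4,5-b]furan-2(3H)-one | CC1=C2[C@H]3OC(=O)[C@@H](C)[C@@H]3CC[C@](C)(O[Si](CC)(CC)CC)C2=CC1 | intermediate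
28 | artabsin | CC1=C2[C@H]3OC(=O)[C@@H](C)[C@@H]3CC[C@](C)(O)C2=CC1 | intermediate
29 | ring-fusion diene isomer of artabsin (C1=C5, C3=C4; C2 is CH2) | CC1=CCC2=C1[C@H]1OC(=O)[C@@H](C)[C@@H]1CC[C@]2(C)O | intermediate
30 | C1-H diene isomer of artabsin, (1R)-configured (C2=C3, C4=C5) | CC1=C2[C@H]3OC(=O)[C@@H](C)[C@@H]3CC[C@](C)(O)[C@@H]2C=C1 | intermediate
31 | absinthin | CC1=C2[C@H]3OC(=O)[C@@H](C)[C@@H]3CC[C@](C)(O)[C@@H]2[C@H]2[C@H]3C=C(C)[C@]4([C@@H]3[C@@](C)(O)CC[C@H]5[C@H](C)C(=O)O[C@H]45)[C@@H]12 | intermediate
32 | anabsinthin | CC1=C2[C@H]3OC(=O)[C@@H](C)[C@@H]3CC[C@](C)(O)[C@@H]2[C@H]2[C@H]3C[C@]4(C)O[C@@]5(C)CC[C@H]6[C@H](C)C(=O)O[C@@H]6[C@@]4([C@@H]35)[C@@H]12 | target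

**Step count and risks**

Total step count: 19. Longest linear sequence: 19 steps from (S)-linalool (4, 6, 9 and 21 are purchased).

Most likely to fail, in order:

Step 18 (isomerization and dimerization). The hydrogen-shift equilibrium may hold the reactive C1-H diene 30 at a very low stationary concentration, so that air oxidation, azulene-forming dehydration or unselective oligomerization overtake the cycloaddition. The fallback sets out from 25 and returns at 31. The gold cyclization is run at −40 °C and quenched cold with Et3N so that the first-formed diene 26 is kept. HF·pyridine/pyridine at −20 °C then frees the tertiary alcohol to give the 5H-diene alcohol F1. On concentration below room temperature a single 1,5-hydrogen shift from C5 to C1 leads straight to 30, so dimerization to 31 starts from the kinetic isomer instead of from equilibrated artabsin.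

Step 13 (enol triflate). The C1 enolate may expel the lactone carboxylate (retro-oxa-Michael), or the base may deprotonate and scramble C11. The fallback sets out from 18 and returns at 22; it forms the triflate before the lactone exists. Silylation of 18 (Me3SiCl, imidazole, CH2Cl2) gives the C6-O-trimethylsilyl ether F2, whose β-silyloxy enolate does not eliminate at −78 °C. KN(SiMe3)2 and the same triflimide give the enol triflate F3. Sonogashira coupling with 21 under the conditions of step 14 gives the enynol ester F4. Pyridinium p-toluenesulfonate in MeOH, then gentle warming, removes the trimethylsilyl group and closes the lactone to 22.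

Step 11 (conjugate borylation). Facial discrimination on the flexible cycloheptenone may be poor and give the C6 epimer that leads to the cis lactone. The fallback sets out from 16 and returns at 18. Nucleophilic epoxidation (tBuOOH, DBU, CH2Cl2) closes the oxirane on the face opposite the C7 side chain to give the epoxy ketone F5. Reductive opening at the α-carbon with the selenoborate from (PhSe)2 and NaBH4 (EtOH, AcOH) gives 18 with the C6 configuration defined by the oxirane.

Further compounds
F1 | step 18 | 5H-diene alcohol (10-hydroxy analogue of 26) | CC1=CC=C2C1[C@H]1OC(=O)[C@@H](C)[C@@H]1CC[C@]2(C)O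
F2 | step 13 | C6-O-trimethylsilyl ether, methyl (2S)-2-[(1S,2R,5S)-5-methyl-4-oxo-5-(triethylsilyloxy)-2-(trimethylsilyloxy)cycloheptyl]propanoate | COC(=O)[C@@H](C)[C@@H]1CC[C@](C)(O[Si](CC)(CC)CC)C(=O)C[C@H]1O[Si](C)(C)C
F3 | step 13 | enol triflate, methyl (2S)-2-[(1S,2S,5S)-5-methyl-5-(triethylsilyloxy)-4-(trifluoromethylsulfonyloxy)-2-(trimethylsilyloxy)cyclohept-3-en-1-yl]propanoate | COC(=O)[C@@H](C)[C@@H]1CC[C@](C)(O[Si](CC)(CC)CC)C(OS(=O)(=O)C(F)(F)F)=C[C@H]1O[Si](C)(C)C
F4 | step 13 | enynol ester, methyl (2S)-2-[(1S,2S,5S)-4-(3-hydroxybut-1-ynyl)-5-methyl-5-(triethylsilyloxy)-2-(trimethylsilyloxy)cyclohept-3-en-1-yl]propanoate | COC(=O)[C@@H](C)[C@@H]1CC[C@](C)(O[Si](CC)(CC)CC)C(C#CC(C)O)=C[C@H]1O[Si](C)(C)C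
F5 | step 11 | epoxy ketone (C5–C6 oxirane of 16, anti to the C7 side chain) | COC(=O)[C@@H](C)[C@@H]1CC[C@](C)(O[Si](CC)(CC)CC)C(=O)[C@H]2O[C@@H]12
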